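The oxolane ring (O1, C2, C3, C4, C5) is made by contraction of a seven-membered 4,5-dihydro-1,3-dioxepin. In one operation a silyl triflate opens this cyclic enol acetal to an aryl oxocarbenium ion tethered to a Z enol ether; C–C closure forms the C2–C3 bond and the ring, and sets C2 and C3 (2,3-cis, 3,4-trans) from the single benzylic centre that becomes C4. The step exploits the benzylic acetal-type carbon C2 between O1 and the guaiacyl ring and the one-carbon branch on C3, which emerges as an aldehyde. Both C2 epimers of the precursor, made by an enantioselective benzyl Mizoroki–Heck reaction, converge on one product.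

Key step: step 5

Remark: the SMILES is read as the (2S,3S,4R)-oxolane, with the aryl group on C2 and the acyloxymethyl group on C3 cis, and the acyloxymethyl group on C3 and the benzyl group on C4 trans.
Remark: which antipode of the phosphoramidite ligand leads to (5R)-6 is to be fixed by a test run on 3; that one is used in step 4.

Step 1
Reactants: 1 vanillin acetate (4-formyl-2-methoxyphenyl acetate); 2 (Z)-but-2-ene-1,4-diol
Product: 3 2-(4-acetoxy-3-methoxyphenyl)-4,7-dihydro-1,3-dioxepin (achiral)
Conditions: PPTS (5 mol%), toluene, reflux, azeotropic removal of water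
Reagents that add atoms: none
Why: Acid-catalysed acetalisation of an aryl aldehyde with a cis-1,4-diol closes the seven-membered ring as water is removed, the acetal carbon lies on a mirror plane so no stereocentre arises, and the weak acid should leave the aryl acetate intact.

Step 2
Reactants: 1 vanillin acetate
Product: 4 4-(hydroxymethyl)-2-methoxyphenyl acetate (4-acetoxy-3-methoxybenzyl alcohol)
Conditions: NaBH4, THF–i-PrOH, 0 °C; aq. NH4Cl
Reagents that add atoms: none
Why: Sodium borohydride reduction of the aromatic aldehyde is much faster at 0 °C than attack on the aryl acetate, so the benzylic alcohol should form chemoselectively; no stereocentre.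

Step 3
Reactants: 4 4-acetoxy-3-methoxybenzyl alcohol
Product: 5 4-acetoxy-3-methoxybenzyl trifluoroacetate
Conditions: (CF3CO)2O, pyridine, CH2Cl2, 0 °C
Reagents that add atoms: trifluoroacetic anhydride, O=C(OC(=O)C(F)(F)F)C(F)(F)F
Why: O-Acylation with the anhydride gives a benzylic ester that zerovalent palladium can ionise, while the para-acetoxy group keeps the benzylic C–O bond from solvolysing on its own; no stereocentre.

Step 4
Reactants: 3 2-(4-acetoxy-3-methoxyphenyl)-4,7-dihydro-1,3-dioxepin; 5 4-acetoxy-3-methoxybenzyl trifluoroacetate
Product: 6 4-[(5R)-5-(4-acetoxy-3-methoxybenzyl)-4,5-dihydro-1,3-dioxepin-2-yl]-2-methoxyphenyl acetate (both C2 epimers)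
Conditions: Pd(dba)2 [bis(dibenzylideneacetone)palladium] (5 mol%), BINOL phosphoramidite of bis(1-phenylethyl)amine (12 mol%, diastereomer with the axis unlike both amine centres, enantiomer as required for (5R)-6), Li2CO3, THF, 50 °C
Reagents that add atoms: none
Why: Enantioselective Mizoroki–Heck reaction of a benzylic electrophile with a cyclic cis-alkene: oxidative addition gives a cationic η3-benzylpalladium complex, whose chiral ligand selects one of the two enantiotopic alkene carbons in the syn carbopalladation and so sets C5 as R, and syn β-hydride elimination, possible only toward the O–CH2 group, releases the enol ether; the configuration at C2 is left open because step 5 erases it.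

Step 5
Reactants: 6 (5R)-2-aryl-5-benzyl-4,5-dihydro-1,3-dioxepin (both C2 epimers)
Product: 8 4-[(2S,3S,4R)-4-(4-acetoxy-3-methoxybenzyl)-3-(hydroxymethyl)oxolan-2-yl]-2-methoxyphenyl acetate, via cis-aldehyde 7 (not isolated)
Conditions: TMSOTf (10 mol%), CH2Cl2, −78 °C; then NaBH4, EtOH–Et3N, −78 to −20 °C
Reagents that add atoms: none
Why: TMSOTf ionises the acetal of 6 at the C2–O1 bond, because the leaving oxygen is the enol oxygen, to give an (E)-aryl oxocarbenium ion on O3 tethered through C4 and C5 to a Z silyl enol ether, and C6 of the enol adds to C2 within this ion pair to give the O-silylated aldehyde, which passes the silyl cation on to the next acetal. The closest known reaction type is the Petasis–Ferrier-type [1,3] O-to-C rearrangement of 4,5-dihydro-1,3-dioxepins to tetrahydrofuran-3-carbaldehydes, an intramolecular Mukaiyama-type aldol addition to an oxocarbenium ion. The oxolane ring (O3, C4, C5, C6 and C2 of 6) closes by a 5-(enolexo)-endo-trig C–C bond formation, which contracts the seven-membered ring to a five-membered one. The new C3 centre is controlled by the benzyl group on the neighbouring carbon, which sits pseudo-equatorial in the envelope transition state so that the C–C bond forms on the opposite face (3,4-trans), and the new C2 centre is set under kinetic control by the compact synclinal approach of the Z enol ether to the E oxocarbenium ion (2,3-cis). The step needs the kinetic 2,3-cis aldehyde and not the all-trans isomer reached by reversible ring opening, which is secured by −78 °C, a catalytic amount of Lewis acid, the weakly donating acetoxyaryl group that disfavours reionisation, and the cold borohydride quench that removes the epimerisable aldehyde as the primary alcohol. Both C2 epimers of 6 give the same oxocarbenium ion, so the mixture should converge on one product.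

Step 6
Reactants: 8 (2S,3S,4R)-alcohol; 9 (E)-4-acetoxycinnamic acid
Product: 10 [(2S,3S,4R)-2-(4-acetoxy-3-methoxyphenyl)-4-(4-acetoxy-3-methoxybenzyl)oxolan-3-yl]methyl (E)-3-(4-acetoxyphenyl)prop-2-enoate
Conditions: EDC·HCl, DMAP (cat.), CH2Cl2, 0 °C to rt
Reagents that add atoms: none
Why: Steglich esterification (carbodiimide activation with DMAP acyl transfer) acylates the only free hydroxyl group, the primary alcohol, with the E alkene retained and no stereocentre touched.

Step 7
Reactants: 10 triacetate ester
Product: 11 [(2S,3S,4R)-2-(4-hydroxy-3-methoxyphenyl)-4-(4-hydroxy-3-methoxybenzyl)oxolan-3-yl]methyl (E)-3-(4-hydroxyphenyl)prop-2-enoate (target)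
Conditions: pyrrolidine (6 equiv), THF, 0 °C to rt; dilute aq. HCl work-up
Reagents that add atoms: none
Why: Aminolysis of the three aryl acetates by pyrrolidine is far faster than attack on the conjugated alkyl ester, which is deactivated further once the coumarate phenol is free, so chemoselective deacetylation should release the target without touching C2, C3 or C4.

Compound list
1 | vanillin acetate (4-formyl-2-methoxyphenyl acetate) | CC(=O)Oc1ccc(C=O)cc1OC | starting material
2 | (Z)-but-2-ene-1,4-diol | OC/C=C\CO | starting material
3 | 2-(4-acetoxy-3-methoxyphenyl)-4,7-dihydro-1,3-dioxepin | CC(=O)Oc1ccc(cc1OC)C1OCC=CCO1 | intermediate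
4 | 4-(hydroxymethyl)-2-methoxyphenyl acetate | CC(=O)Oc1ccc(CO)cc1OC | intermediate
5 | 4-acetoxy-3-methoxybenzyl trifluoroacetate | CC(=O)Oc1ccc(COC(=O)C(F)(F)F)cc1OC | intermediate
6 | 4-[(5R)-5-(4-acetoxy-3-methoxybenzyl)-4,5-dihydro-1,3-dioxepin-2-yl]-2-methoxyphenyl acetate, both C2 epimers | CC(=O)Oc1ccc(cc1OC)C1OC[C@H](Cc2ccc(OC(C)=O)c(OC)c2)C=CO1 | intermediate
7 | 4-[(2S,3R,4R)-4-(4-acetoxy-3-methoxybenzyl)-3-formyloxolan-2-yl]-2-methoxyphenyl acetate | COc1cc(C[C@H]2CO[C@H](c3ccc(OC(C)=O)c(OC)c3)[C@@H]2C=O)ccc1OC(C)=O | intermediate (not isolated)
8 | 4-[(2S,3S,4R)-4-(4-acetoxy-3-methoxybenzyl)-3-(hydroxymethyl)oxolan-2-yl]-2-methoxyphenyl acetate | COc1cc(C[C@H]2CO[C@H](c3ccc(OC(C)=O)c(OC)c3)[C@@H]2CO)ccc1OC(C)=O | intermediate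
9 | (E)-4-acetoxycinnamic acid | CC(=O)Oc1ccc(/C=C/C(O)=O)cc1 | starting material
10 | [(2S,3S,4R)-2-(4-acetoxy-3-methoxyphenyl)-4-(4-acetoxy-3-methoxybenzyl)oxolan-3-yl]methyl (E)-3-(4-acetoxyphenyl)prop-2-enoate | COc1cc(C[C@H]2CO[C@H](c3ccc(OC(C)=O)c(OC)c3)[C@@H]2COC(=O)/C=C/c2ccc(OC(C)=O)cc2)ccc1OC(C)=O | intermediate
11 | [(2S,3S,4R)-2-(4-hydroxy-3-methoxyphenyl)-4-(4-hydroxy-3-methoxybenzyl)oxolan-3-yl]methyl (E)-3-(4-hydroxyphenyl)prop-2-enoate | COc1cc(C[C@H]2CO[C@H](c3ccc(O)c(OC)c3)[C@@H]2COC(=O)/C=C/c2ccc(O)cc2)ccc1O | target

Total step count: 7
Longest linear sequence: 6 steps (steps 2, 3, 4, 5, 6, 7 from vanillin acetate)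

Steps most likely to fail

1. Step 4. The chiral ligand may fail to distinguish the two enantiotopic alkene carbons during carbopalladation, so that C5 forms with low enantiomeric purity. Fallback: resolution in place of asymmetric catalysis. It sets out from 3 and 5, which are coupled with an achiral catalyst (Pd(OAc)2, PPh3, Li2CO3, THF, 50 °C) to give the racemic dioxepin, that is 6 together with the (5S)-enantiomer of 6 F1. The conditions of step 5 then give the racemic alcohol, 8 together with the enantiomeric alcohol F3, formed by way of the enantiomeric aldehyde F2. The two alcohols are separated by preparative chromatography on a chiral stationary phase (cellulose tris(3,5-dimethylphenylcarbamate)), and the route is rejoined at 8.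

2. Step 5. The kinetic 2,3-cis aldehyde may reopen under the Lewis acid and drift to the all-trans isomer, or enolise at C3, before the hydride quench reaches it. Fallback: a reductive ring contraction in one organoaluminium manifold in place of catalysis followed by external reduction. It sets out from 6, which is treated with (i-Bu)3Al (3 equiv) in CH2Cl2 at −78 °C. The trialkylaluminium should act as the Lewis acid for the same seven-to-five contraction and then reduce the aluminium-bound carbonyl group by β-hydride transfer from an isobutyl group as soon as it forms. Aldehyde 7 would then never be present as a free, equilibrating species, and the aryl acetates should not be reduced at this temperature. The route is rejoined at 8; the fallback makes no compound outside the list (none, F0).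

3. Step 7. Aminolysis of the coumarate ester or conjugate addition of the amine to its double bond may compete with removal of the three aryl acetates. Fallback: deprotection before the ester is made, then a chemoselective esterification without protecting groups. It sets out from 8, whose two aryl acetates are removed (K2CO3, MeOH, 0 °C) to give the bis-phenol alcohol F4. Mitsunobu esterification of F4 with unprotected (E)-4-hydroxycinnamic acid (PPh3, DIAD, THF, 0 °C) follows. Only the carboxylic acid is acidic enough to serve as the nucleophile and only the primary alcohol is activated, so the phenols should stay untouched. The route is rejoined at 11.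

Further compounds
F1 | step 4 | 4-[(5S)-5-(4-acetoxy-3-methoxybenzyl)-4,5-dihydro-1,3-dioxepin-2-yl]-2-methoxyphenyl acetate, both C2 epimers | CC(=O)Oc1ccc(cc1OC)C1OC[C@@H](Cc2ccc(OC(C)=O)c(OC)c2)C=CO1
F2 | step 4 | 4-[(2R,3S,4S)-4-(4-acetoxy-3-methoxybenzyl)-3-formyloxolan-2-yl]-2-methoxyphenyl acetate | COc1cc(C[C@@H]2CO[C@@H](c3ccc(OC(C)=O)c(OC)c3)[C@H]2C=O)ccc1OC(C)=O
F3 | step 4 | 4-[(2R,3R,4S)-4-(4-acetoxy-3-methoxybenzyl)-3-(hydroxymethyl)oxolan-2-yl]-2-methoxyphenyl acetate | COc1cc(C[C@@H]2CO[C@@H](c3ccc(OC(C)=O)c(OC)c3)[C@H]2CO)ccc1OC(C)=O
F0 | step 5 | none | none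
F4 | step 7 | 4-[(2S,3S,4R)-4-(4-hydroxy-3-methoxybenzyl)-3-(hydroxymethyl)oxolan-2-yl]-2-methoxyphenol | COc1cc(C[C@H]2CO[C@H](c3ccc(O)c(OC)c3)[C@@H]2CO)ccc1O
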